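Rings are lettered A to H from the 2,4,6-trihydroxyphenyl end to the 3,4,5-trihydroxyphenyl end. The target has no stereocentre, so only regiochemistry must be controlled, and it is fixed by the substitution patterns of the building blocks.
Cuts: the 21 O–CH3 bonds of a fully methylated precursor; then the aryl ether bond from the O on C4 of ring B to C1 of ring C (the carbon next to the only C–H of ring C); then the C1–C2 bond of ring A, which opens that ring to a 6-aryloxy-3,5-dioxohexanoate; then the five remaining aryl ether bonds.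
Feature used: ring A is a phloroglucinol whose ether carbon C1 lies between the hydroxylated C2 and C6, with a third oxygen on C4. This is the oxygen pattern of an acetate-type triketide with an aryloxy group on its last carbon, so the crowded ring A–O–ring B ether can be made by O-alkylation at an sp3 carbon before ring A exists.
Forward, arm 1: rings H, G and F are joined by copper-catalysed etherification of a phenol with a bromobenzaldehyde, each formyl group then being turned into the next phenol by Baeyer–Villiger oxidation. A ring D–E bromo aldehyde is attached next, then ring C, to give the ring C–H hexamer phenol.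
Forward, arm 2: 4-iodo-3,5-dimethoxyphenol (ring B) is O-alkylated and extended to the triketide ester, ring A is closed by Claisen cyclisation and methylated. The AB iodide and the hexamer phenol are then joined, and all methyl ethers are cleaved with BBr3.

Key step: step 15

Step 1
Reactants: 1 3,4,5-trimethoxyphenol; 2 2-bromo-3,4,5-trimethoxybenzaldehyde
Product: 3 3,4,5-trimethoxy-2-(3,4,5-trimethoxyphenoxy)benzaldehyde (ring G–H aldehyde)
Conditions: CuI (10 mol %), N,N-dimethylglycine·HCl (30 mol %), Cs2CO3, 1,4-dioxane, 100 °C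
Reagents that add atoms: none
Why: Ullmann-type copper-catalysed diaryl ether synthesis; the unhindered phenoxide of 1 should displace bromide from 2, whose C–Br bond is activated by the ortho formyl group, as in the classical etherifications of 2-bromo-3,4,5-trimethoxybenzoyl compounds.

Step 2
Reactants: 3 ring G–H aldehyde
Product: 5 3,4,5-trimethoxy-2-(3,4,5-trimethoxyphenoxy)phenol (ring G–H phenol), via aryl formate 4 (not isolated)
Conditions: mCPBA, CH2Cl2, 0 °C → rt; then K2CO3 (cat.), MeOH, rt
Reagents that add atoms: 3-chloroperoxybenzoic acid (mCPBA), O=C(OO)c1cccc(Cl)c1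
Why: Baeyer–Villiger (Dakin-type) oxidation; the aryl group, made electron-rich by the ortho aryloxy and para methoxy groups, should migrate in preference to hydride, and the formate is cleaved by base-catalysed methanolysis.

Step 3
Reactants: 5 ring G–H phenol; 6 3-bromo-4,5-dimethoxybenzaldehyde
Product: 7 3,4-dimethoxy-5-[3,4,5-trimethoxy-2-(3,4,5-trimethoxyphenoxy)phenoxy]benzaldehyde (ring F–H aldehyde)
Conditions: CuI (10 mol %), N,N-dimethylglycine·HCl (30 mol %), Cs2CO3, 1,4-dioxane, 100 °C
Reagents that add atoms: none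
Why: Ullmann-type etherification of the kind long used with 5-bromoveratraldehyde; phenol 5 has one ortho substituent and the bromide of 6 is flanked by a single methoxy group.

Step 4
Reactants: 7 ring F–H aldehyde
Product: 9 3,4-dimethoxy-5-[3,4,5-trimethoxy-2-(3,4,5-trimethoxyphenoxy)phenoxy]phenol (ring F–H phenol), via aryl formate 8 (not isolated)
Conditions: mCPBA, CH2Cl2, 0 °C → rt; then K2CO3 (cat.), MeOH, rt
Reagents that add atoms: 3-chloroperoxybenzoic acid (mCPBA), O=C(OO)c1cccc(Cl)c1
Why: Baeyer–Villiger oxidation as for 3,4,5-trimethoxybenzaldehyde, the para methoxy group directing aryl migration; methanolysis frees the phenol on C1 of ring F.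

Step 5
Reactants: 10 5-bromo-1,2,3-trimethoxybenzene
Product: 11 6-bromo-2,3,4-trimethoxybenzaldehyde
Conditions: Cl2CHOMe, TiCl4, CH2Cl2, 0 °C; then H2O
Reagents that add atoms: dichloromethyl methyl ether, COC(Cl)Cl; water, O
Why: Rieche formylation (Friedel–Crafts type); the two open positions of 10 are equivalent and lie ortho and para to methoxy groups, so a single regioisomer should form.

Step 6
Reactants: 11 6-bromo-2,3,4-trimethoxybenzaldehyde
Product: 13 6-bromo-2,3,4-trimethoxyphenol (ring E unit), via aryl formate 12 (not isolated)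
Conditions: mCPBA, CH2Cl2, 0 °C → rt; then K2CO3 (cat.), MeOH, rt
Reagents that add atoms: 3-chloroperoxybenzoic acid (mCPBA), O=C(OO)c1cccc(Cl)c1
Why: Baeyer–Villiger oxidation; the ortho and para methoxy groups favour aryl migration, and the aryl bromide is inert to peracid.

Step 7
Reactants: 13 6-bromo-2,3,4-trimethoxyphenol; 14 4-bromo-3,5-dimethoxybenzaldehyde
Product: 15 4-(6-bromo-2,3,4-trimethoxyphenoxy)-3,5-dimethoxybenzaldehyde (ring D–E bromo aldehyde)
Conditions: 14 (2 equiv), CuI (20 mol %), picolinic acid (40 mol %), K3PO4, DMSO, 110 °C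
Reagents that add atoms: none
Why: Ullmann-type etherification under the picolinic acid conditions devised for hindered partners; the C–Br bond of 14 is activated by the para formyl group, while the bromide of 13 sits on a far more electron-rich phenoxide ring and should stay untouched when 14 is in excess.

Step 8
Reactants: 15 ring D–E bromo aldehyde; 9 ring F–H phenol
Product: 16 ring D–H pentamer aldehyde (15 with Br replaced by the aryloxy group of 9)
Conditions: CuI (20 mol %), N,N-dimethylglycine·HCl (60 mol %), Cs2CO3, 1,4-dioxane, 105 °C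
Reagents that add atoms: none
Why: Ullmann-type etherification of an unhindered phenol with an aryl bromide bearing one ortho substituent; the non-enolisable formyl group on ring D tolerates carbonate base.

Step 9
Reactants: 16 ring D–H pentamer aldehyde
Product: 18 ring D–H pentamer phenol (OH on C1 of ring D), via aryl formate 17 (not isolated)
Conditions: mCPBA, CH2Cl2, 0 °C → rt; then K2CO3 (cat.), MeOH, rt
Reagents that add atoms: 3-chloroperoxybenzoic acid (mCPBA), O=C(OO)c1cccc(Cl)c1
Why: Baeyer–Villiger oxidation of a 4-aryloxybenzaldehyde, a standard way to 4-aryloxyphenols; the para aryloxy group supports aryl migration and the methyl aryl ethers do not react with peracid at this temperature.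

Step 10
Reactants: 18 ring D–H pentamer phenol; 2 2-bromo-3,4,5-trimethoxybenzaldehyde
Product: 19 ring C–H hexamer aldehyde (2 with Br replaced by the aryloxy group of 18)
Conditions: CuI (20 mol %), N,N-dimethylglycine·HCl (60 mol %), Cs2CO3, 1,4-dioxane, 100 °C
Reagents that add atoms: none
Why: Repeat of the ortho-formyl-assisted Ullmann etherification of step 1, here with a phenol flanked by two hydrogens.

Step 11
Reactants: 19 ring C–H hexamer aldehyde
Product: 21 ring C–H hexamer phenol (OH on C1 of ring C), via aryl formate 20 (not isolated)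
Conditions: mCPBA, CH2Cl2, 0 °C → rt; then K2CO3 (cat.), MeOH, rt
Reagents that add atoms: 3-chloroperoxybenzoic acid (mCPBA), O=C(OO)c1cccc(Cl)c1
Why: Baeyer–Villiger oxidation as in step 2, with the same ortho aryloxy and para methoxy groups driving aryl migration.

Step 12
Reactants: 22 2-iodo-1,3-dimethoxybenzene
Product: 24 4-iodo-3,5-dimethoxyphenol (ring B unit), via arylboronic pinacol ester 23 (not isolated)
Conditions: [Ir(OMe)(cod)]2 (1.5 mol %), 4,4'-di-tert-butyl-2,2'-bipyridine (3 mol %), B2pin2 (0.6 equiv), THF, 80 °C; then aq NaOH, H2O2, 0 °C → rt; aq HCl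
Reagents that add atoms: hydrogen peroxide, OO; bis(pinacolato)diboron, CC1(C)OB(OC1(C)C)B1OC(C)(C)C(C)(C)O1 (its atoms stay only in intermediate 23)
Why: Iridium-catalysed C–H borylation is governed by sterics and should occur only at C5 of 22, the one position without an ortho substituent; oxidation of the C–B bond with basic peroxide gives the phenol and leaves the aryl iodide untouched.

Step 13
Reactants: 24 4-iodo-3,5-dimethoxyphenol; 25 2-chloro-N-methoxy-N-methylacetamide
Product: 26 2-(4-iodo-3,5-dimethoxyphenoxy)-N-methoxy-N-methylacetamide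
Conditions: K2CO3, NaI (cat.), acetone, reflux
Reagents that add atoms: none
Why: Williamson ether synthesis at an activated primary chloride (Finkelstein-assisted); this SN2 step makes the O–C bond that later is the crowded ring B–O–ring A ether.

Step 14
Reactants: 26 2-(4-iodo-3,5-dimethoxyphenoxy)-N-methoxy-N-methylacetamide; 27 methyl acetoacetate
Product: 28 methyl 6-(4-iodo-3,5-dimethoxyphenoxy)-3,5-dioxohexanoate
Conditions: 27 (2.5 equiv), LiN(iPr)2 (5 equiv), THF, −78 → 0 °C; then 26, −78 → 0 °C; 1 M HCl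
Reagents that add atoms: none
Why: Acylation of the acetoacetate dianion at its terminal carbon by an N-methoxy-N-methylamide; the chelated tetrahedral adduct prevents over-addition and releases the 3,5-dioxo ester on acidic work-up.

Step 15
Reactants: 28 methyl 6-(4-iodo-3,5-dimethoxyphenoxy)-3,5-dioxohexanoate
Product: 30 2-(4-iodo-3,5-dimethoxyphenoxy)benzene-1,3,5-triol (AB unit, ring A free), via cyclohexanetrione 29 (not isolated)
Conditions: NaOMe (5 equiv), MeOH, reflux, Ar; then aq HCl, 0 °C
Reagents that add atoms: none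
Why: Methoxide equilibrates all enolates of 28; the C6 enolate (alpha to the C5 ketone and to the aryloxy oxygen, which acidifies it) adds to the C1 ester carbonyl and expels methoxide, so that chain C6 becomes C1 and chain C1 becomes C2 of ring A, and the trione 29 enolises to the aromatic triol, held as its phenoxide. The closest known reactions are the Dieckmann-type Claisen cyclisation of 5-oxo esters to cyclohexane-1,3-diones and the base-mediated closure of 3,5-dioxohexanoate esters to phloroglucinol. Ring A closes by a 6-(enolexo)-exo-trig acyl substitution, which is favoured, whereas any aldol closure of this chain would give only a four-membered ring. No stereocentre is formed. The step needs carbon acylation to win over oxygen acylation to the 4-hydroxy-2-pyrone: in methanolic methoxide the pyrone is reopened to 28 while aromatisation of 29 is irreversible, so material should drain to 30. The aryl iodide and the aryl ether are inert to methoxide in the absence of copper.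

Step 16
Reactants: 30 2-(4-iodo-3,5-dimethoxyphenoxy)benzene-1,3,5-triol
Product: 31 2-(4-iodo-3,5-dimethoxyphenoxy)-1,3,5-trimethoxybenzene (AB iodide)
Conditions: Me2SO4, K2CO3, acetone, reflux
Reagents that add atoms: dimethyl sulfate, COS(=O)(=O)OC
Why: Exhaustive O-methylation with dimethyl sulfate and K2CO3 in acetone, the usual conditions for turning phloroglucinols into trimethyl ethers with little C-methylation; it masks ring A for the copper step.

Step 17
Reactants: 21 ring C–H hexamer phenol; 31 AB iodide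
Product: 32 henicosa-O-methyl ether of the target (rings A–H, all 21 oxygens as OMe)
Conditions: 31 (1.5 equiv), CuI (20 mol %), picolinic acid (40 mol %), K3PO4, DMSO, 110 °C, Ar
Reagents that add atoms: none
Why: Ullmann-type etherification with the CuI/picolinic acid system suited to ortho-substituted partners; aryl halides flanked by two methoxy groups have long been coupled with polymethoxyphenols in phlorotannin chemistry, and the iodide was chosen over the bromide to ease this step.

Step 18
Reactants: 32 henicosa-O-methyl ether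
Product: 33 CNP0309601.0 (target)
Conditions: BBr3 (excess), CH2Cl2, −78 °C → rt, Ar; then H2O, 0 °C
Reagents that add atoms: none
Why: Lewis acid cleavage of aryl methyl ethers by BBr3 (bromide attacks the methyl group of the boron-bound ether), which leaves diaryl ether bonds intact; a large excess of reagent and exclusion of air are planned because 21 ethers must fall and the pyrogallol-type rings of 33 oxidise readily.

Compound list
1 | 3,4,5-trimethoxyphenol | COc1cc(O)cc(OC)c1OC | starting material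
2 | 2-bromo-3,4,5-trimethoxybenzaldehyde | COc1cc(C=O)c(Br)c(OC)c1OC | starting material
3 | 3,4,5-trimethoxy-2-(3,4,5-trimethoxyphenoxy)benzaldehyde | COc1cc(C=O)c(Oc2cc(OC)c(OC)c(OC)c2)c(OC)c1OC | intermediate
4 | 3,4,5-trimethoxy-2-(3,4,5-trimethoxyphenoxy)phenyl formate | COc1cc(OC=O)c(Oc2cc(OC)c(OC)c(OC)c2)c(OC)c1OC | intermediate
5 | 3,4,5-trimethoxy-2-(3,4,5-trimethoxyphenoxy)phenol | COc1cc(O)c(Oc2cc(OC)c(OC)c(OC)c2)c(OC)c1OC | intermediate
6 | 3-bromo-4,5-dimethoxybenzaldehyde | COc1cc(C=O)cc(Br)c1OC | starting material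
7 | 3,4-dimethoxy-5-[3,4,5-trimethoxy-2-(3,4,5-trimethoxyphenoxy)phenoxy]benzaldehyde | COc1cc(C=O)cc(Oc2cc(OC)c(OC)c(OC)c2Oc2cc(OC)c(OC)c(OC)c2)c1OC | intermediate
8 | formate of 9 (ring F–H aryl formate) | COc1cc(OC=O)cc(Oc2cc(OC)c(OC)c(OC)c2Oc2cc(OC)c(OC)c(OC)c2)c1OC | intermediate
9 | 3,4-dimethoxy-5-[3,4,5-trimethoxy-2-(3,4,5-trimethoxyphenoxy)phenoxy]phenol | COc1cc(O)cc(Oc2cc(OC)c(OC)c(OC)c2Oc2cc(OC)c(OC)c(OC)c2)c1OC | intermediate
10 | 5-bromo-1,2,3-trimethoxybenzene | COc1cc(Br)cc(OC)c1OC | starting material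
11 | 6-bromo-2,3,4-trimethoxybenzaldehyde | COc1cc(Br)c(C=O)c(OC)c1OC | intermediate
12 | 6-bromo-2,3,4-trimethoxyphenyl formate | COc1cc(Br)c(OC=O)c(OC)c1OC | intermediate
13 | 6-bromo-2,3,4-trimethoxyphenol | COc1cc(Br)c(O)c(OC)c1OC | intermediate
14 | 4-bromo-3,5-dimethoxybenzaldehyde | COc1cc(C=O)cc(OC)c1Br | starting material
15 | 4-(6-bromo-2,3,4-trimethoxyphenoxy)-3,5-dimethoxybenzaldehyde | COc1cc(C=O)cc(OC)c1Oc1c(Br)cc(OC)c(OC)c1OC | intermediate
16 | ring D–H pentamer aldehyde (15 with Br replaced by the aryloxy group of 9; CHO on C1 of ring D) | COc1cc(C=O)cc(OC)c1Oc1c(Oc2cc(OC)c(OC)c(Oc3cc(OC)c(OC)c(OC)c3Oc3cc(OC)c(OC)c(OC)c3)c2)cc(OC)c(OC)c1OC | intermediate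
17 | ring D–H pentamer aryl formate (OCHO in place of CHO of 16) | COc1cc(OC=O)cc(OC)c1Oc1c(Oc2cc(OC)c(OC)c(Oc3cc(OC)c(OC)c(OC)c3Oc3cc(OC)c(OC)c(OC)c3)c2)cc(OC)c(OC)c1OC | intermediate
18 | ring D–H pentamer phenol (OH in place of CHO of 16) | COc1cc(O)cc(OC)c1Oc1c(Oc2cc(OC)c(OC)c(Oc3cc(OC)c(OC)c(OC)c3Oc3cc(OC)c(OC)c(OC)c3)c2)cc(OC)c(OC)c1OC | intermediate
19 | ring C–H hexamer aldehyde (2 with Br replaced by the aryloxy group of 18; CHO on C1 of ring C) | COc1cc(C=O)c(Oc2cc(OC)c(Oc3c(Oc4cc(OC)c(OC)c(Oc5cc(OC)c(OC)c(OC)c5Oc5cc(OC)c(OC)c(OC)c5)c4)cc(OC)c(OC)c3OC)c(OC)c2)c(OC)c1OC | intermediate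
20 | ring C–H hexamer aryl formate (OCHO in place of CHO of 19) | COc1cc(OC=O)c(Oc2cc(OC)c(Oc3c(Oc4cc(OC)c(OC)c(Oc5cc(OC)c(OC)c(OC)c5Oc5cc(OC)c(OC)c(OC)c5)c4)cc(OC)c(OC)c3OC)c(OC)c2)c(OC)c1OC | intermediate
21 | ring C–H hexamer phenol (OH in place of CHO of 19) | COc1cc(O)c(Oc2cc(OC)c(Oc3c(Oc4cc(OC)c(OC)c(Oc5cc(OC)c(OC)c(OC)c5Oc5cc(OC)c(OC)c(OC)c5)c4)cc(OC)c(OC)c3OC)c(OC)c2)c(OC)c1OC | intermediate
22 | 2-iodo-1,3-dimethoxybenzene | COc1cccc(OC)c1I | starting material
23 | 2-(4-iodo-3,5-dimethoxyphenyl)-4,4,5,5-tetramethyl-1,3,2-dioxaborolane | COc1cc(B2OC(C)(C)C(C)(C)O2)cc(OC)c1I | intermediate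
24 | 4-iodo-3,5-dimethoxyphenol | COc1cc(O)cc(OC)c1I | intermediate
25 | 2-chloro-N-methoxy-N-methylacetamide | CON(C)C(=O)CCl | starting material
26 | 2-(4-iodo-3,5-dimethoxyphenoxy)-N-methoxy-N-methylacetamide | CON(C)C(=O)COc1cc(OC)c(I)c(OC)c1 | intermediate
27 | methyl acetoacetate | COC(=O)CC(C)=O | starting material
28 | methyl 6-(4-iodo-3,5-dimethoxyphenoxy)-3,5-dioxohexanoate | COC(=O)CC(=O)CC(=O)COc1cc(OC)c(I)c(OC)c1 | intermediate
29 | 2-(4-iodo-3,5-dimethoxyphenoxy)cyclohexane-1,3,5-trione | O=C1CC(=O)C(Oc2cc(OC)c(I)c(OC)c2)C(=O)C1 | intermediate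
30 | 2-(4-iodo-3,5-dimethoxyphenoxy)benzene-1,3,5-triol | Oc1cc(O)c(Oc2cc(OC)c(I)c(OC)c2)c(O)c1 | intermediate
31 | 2-(4-iodo-3,5-dimethoxyphenoxy)-1,3,5-trimethoxybenzene | COc1cc(OC)c(Oc2cc(OC)c(I)c(OC)c2)c(OC)c1 | intermediate
32 | henicosa-O-methyl ether of the target | COc1cc(OC)c(Oc2cc(OC)c(Oc3cc(OC)c(OC)c(OC)c3Oc3cc(OC)c(Oc4c(Oc5cc(OC)c(OC)c(Oc6cc(OC)c(OC)c(OC)c6Oc6cc(OC)c(OC)c(OC)c6)c5)cc(OC)c(OC)c4OC)c(OC)c3)c(OC)c2)c(OC)c1 | intermediate
33 | CNP0309601.0 | Oc1cc(O)c(Oc2cc(O)c(Oc3cc(O)c(O)c(O)c3Oc3cc(O)c(Oc4c(Oc5cc(O)c(O)c(Oc6cc(O)c(O)c(O)c6Oc6cc(O)c(O)c(O)c6)c5)cc(O)c(O)c4O)c(O)c3)c(O)c2)c(O)c1 | target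

Total step count: 18 steps.
Longest linear sequence: 10 steps (steps 1, 2, 3, 4, 8, 9, 10, 11, 17, 18).

Steps most likely to fail

Step 7. The ether to be made carries four ortho substituents, so the copper-bound phenoxide of 13 may fail to engage the doubly flanked C–Br bond of 14. Material would then be lost by condensation of 13 or of product 15 through their own bromine, giving oligomers. The fallback sets out from 13 and avoids copper. Commercial syringaldehyde (4-hydroxy-3,5-dimethoxybenzaldehyde, COc1cc(C=O)cc(OC)c1O) would be deoxyfluorinated with the chloroimidazolium chloride/CsF reagent PhenoFluorMix in toluene at 110 °C to 4-fluoro-3,5-dimethoxybenzaldehyde F1. The caesium phenoxide of 13 (Cs2CO3, DMSO, 130 °C) would then displace fluoride para to the formyl group in an addition–elimination (SNAr) that cannot touch an aryl bromide. This comes back to the route at 15.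

Step 17. Substitution at the iodide flanked by two methoxy groups may be too slow, so that 31 loses iodine by reduction and 21 is recovered. The fallback sets out from 21 and grows rings B and A on the hexamer, with the halide partner activated and ring A made by the same Claisen closure. Compound 21 would be etherified with 14, whose bromide is activated by its para formyl group (CuI, picolinic acid, K3PO4, DMSO), to the ring B–H heptamer aldehyde F2. Baeyer–Villiger oxidation with mCPBA through the heptamer aryl formate F3 and methanolysis would give the heptamer phenol F4. Alkylation with 25 (K2CO3, NaI, acetone) would give the N-methoxy-N-methylamide F5, and acylation of the dianion of 27 the triketide ester F6. Closure with NaOMe in MeOH through the trione F7 would give the octamer F8, in which ring A is a free triol and the other rings carry 18 methyl ethers. BBr3 then cleaves these ethers and the route is rejoined at 33.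

Step 15. Oxygen acylation by the C5 enol may divert 28 to the pyrone faster than it reopens, or methoxide may cleave the 1,3-dicarbonyl chain by retro-Claisen attack before C6 acylates. The fallback sets out from 24 and brings ring A in as a preformed arene. The phenoxide of 24 (Cs2CO3, DMSO, 120 °C) would displace fluoride from 4-fluoro-3,5-dimethoxybenzaldehyde F1, made as above, to give 4-(4-iodo-3,5-dimethoxyphenoxy)-3,5-dimethoxybenzaldehyde F9. Buffered Baeyer–Villiger oxidation (mCPBA, NaHCO3, CH2Cl2, 0 °C) through the aryl formate F10 and methanolysis would give 4-(4-iodo-3,5-dimethoxyphenoxy)-3,5-dimethoxyphenol F11. Methylation (Me2SO4, K2CO3, acetone) comes back to the route at 31.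

Further compounds
F1 | step 7 | 4-fluoro-3,5-dimethoxybenzaldehyde | COc1cc(C=O)cc(OC)c1F
F2 | step 17 | ring B–H heptamer aldehyde (14 with Br replaced by the aryloxy group of 21) | COc1cc(C=O)cc(OC)c1Oc1cc(OC)c(OC)c(OC)c1Oc1cc(OC)c(Oc2c(Oc3cc(OC)c(OC)c(Oc4cc(OC)c(OC)c(OC)c4Oc4cc(OC)c(OC)c(OC)c4)c3)cc(OC)c(OC)c2OC)c(OC)c1
F3 | step 17 | ring B–H heptamer aryl formate (OCHO in place of CHO of F2) | COc1cc(OC=O)cc(OC)c1Oc1cc(OC)c(OC)c(OC)c1Oc1cc(OC)c(Oc2c(Oc3cc(OC)c(OC)c(Oc4cc(OC)c(OC)c(OC)c4Oc4cc(OC)c(OC)c(OC)c4)c3)cc(OC)c(OC)c2OC)c(OC)c1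
F4 | step 17 | ring B–H heptamer phenol (OH on C1 of ring B) | COc1cc(O)cc(OC)c1Oc1cc(OC)c(OC)c(OC)c1Oc1cc(OC)c(Oc2c(Oc3cc(OC)c(OC)c(Oc4cc(OC)c(OC)c(OC)c4Oc4cc(OC)c(OC)c(OC)c4)c3)cc(OC)c(OC)c2OC)c(OC)c1
F5 | step 17 | N-methoxy-N-methyl-2-(heptamer-oxy)acetamide (F4 O-alkylated by 25) | CON(C)C(=O)COc1cc(OC)c(Oc2cc(OC)c(OC)c(OC)c2Oc2cc(OC)c(Oc3c(Oc4cc(OC)c(OC)c(Oc5cc(OC)c(OC)c(OC)c5Oc5cc(OC)c(OC)c(OC)c5)c4)cc(OC)c(OC)c3OC)c(OC)c2)c(OC)c1
F6 | step 17 | methyl 6-(heptamer-oxy)-3,5-dioxohexanoate | COC(=O)CC(=O)CC(=O)COc1cc(OC)c(Oc2cc(OC)c(OC)c(OC)c2Oc2cc(OC)c(Oc3c(Oc4cc(OC)c(OC)c(Oc5cc(OC)c(OC)c(OC)c5Oc5cc(OC)c(OC)c(OC)c5)c4)cc(OC)c(OC)c3OC)c(OC)c2)c(OC)c1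
F7 | step 17 | 2-(heptamer-oxy)cyclohexane-1,3,5-trione | O=C1CC(=O)C(Oc2cc(OC)c(Oc3cc(OC)c(OC)c(OC)c3Oc3cc(OC)c(Oc4c(Oc5cc(OC)c(OC)c(Oc6cc(OC)c(OC)c(OC)c6Oc6cc(OC)c(OC)c(OC)c6)c5)cc(OC)c(OC)c4OC)c(OC)c3)c(OC)c2)C(=O)C1
F8 | step 17 | octamer with ring A as free triol and rings B–H as 18 methyl ethers | Oc1cc(O)c(Oc2cc(OC)c(Oc3cc(OC)c(OC)c(OC)c3Oc3cc(OC)c(Oc4c(Oc5cc(OC)c(OC)c(Oc6cc(OC)c(OC)c(OC)c6Oc6cc(OC)c(OC)c(OC)c6)c5)cc(OC)c(OC)c4OC)c(OC)c3)c(OC)c2)c(O)c1
F9 | step 15 | 4-(4-iodo-3,5-dimethoxyphenoxy)-3,5-dimethoxybenzaldehyde | COc1cc(C=O)cc(OC)c1Oc1cc(OC)c(I)c(OC)c1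
F10 | step 15 | 4-(4-iodo-3,5-dimethoxyphenoxy)-3,5-dimethoxyphenyl formate | COc1cc(OC=O)cc(OC)c1Oc1cc(OC)c(I)c(OC)c1
F11 | step 15 | 4-(4-iodo-3,5-dimethoxyphenoxy)-3,5-dimethoxyphenol | COc1cc(O)cc(OC)c1Oc1cc(OC)c(I)c(OC)c1
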